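Compound numbers 1–22 are those of the list after the steps. F and A labels are defined in the closing block.

## Analysis of the target

Target 22 is a 5-deoxy proanthocyanidin dimer. It consists of two 7,3′,4′-trihydroxyflavan-3-ol units: the upper one (benzo ring A, catechol ring B, pyran ring C) is bonded through its C4 to C6 of the benzo ring D of the lower one (catechol ring E, pyran ring F). There are five stereocentres. Upper C2, C3 and C4 are 2R,3S,4R and all-trans, with ring B and ring D on one face of ring C and the 3-hydroxyl on the other. Lower C2 and C3 are 2S,3S and cis, so the lower unit belongs to the enantiomeric flavan series and has the 2,3 relation that hydroboration or equilibration does not give directly; the two halves cannot come from one natural flavanoid. The eight free hydroxyls include two air-sensitive catechols, and both C2 atoms are benzylic aryl-ether carbons that open to quinone methides in acid or base, so the free polyphenol can only be released last, under neutral conditions. The hard points are the substitution pattern of ring D (link at C6, pyran oxygen para to it), the configuration at upper C4, and an enantioselective entry to the cis lower heterocycle. The route rests on the lower C3–C4 bond: C4 hangs on ring D carbon C4a and C3 is next to the benzylic ether carbon C2 on the ring D oxygen O1, so as a C3=C4 alkene ring F is one olefin bond away from a resorcinol ring D bearing a vinyl group on C4a and a 1-arylallyl group on O1.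

## Retrosynthetic reasoning

22 from 21. All seven O–benzyl bonds are cut last. Benzyl is the only group used, so one neutral hydrogenolysis frees every hydroxyl, including the upper 3-hydroxyl. No acid, base or fluoride meets the free polyphenol.

21 from 20 from 19. The lower C3–O bond is kept but its configuration is corrected through ketone 20. Only the trans alcohol 19 is directly reachable from an alkene, so the C3 centre is erased by oxidation and rebuilt by hydride delivery anti to ring E. The forward reduction must outrun enolisation towards C2.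

19 from 17. The lower C3–O and C4–H bonds are traced back to the C3=C4 double bond of flav-3-ene 17. Hydroboration must put boron on C3, which the para benzyloxy group of ring D and the allylic oxygen both favour, and on the face away from ring E.

17 from 16. The lower C3=C4 bond is cut by ring-closing metathesis. It is the one bond of ring F that carries no stereochemistry in 17, so cutting it leaves an acyclic precursor in which lower C2 is already fixed. Diene 16 has a vinyl group on ring D and a 1-arylallyl ether on the ring D oxygen. The forward reaction only has to join two terminal alkenes.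

16 from 15 from 13 and 4. The upper 3-O-benzyl group is removed first, giving 15. Then the lower O1–C2 bond is cut to vinylphenol 13 and linear cinnamyl carbonate 4. This is the only C–heteroatom bond at C2, and an iridium-catalysed branched-selective allylic etherification can form it with the configuration set by the ligand, independent of the remote upper unit. Benzylation of the upper 3-hydroxyl is placed after this step because only then is the ring D phenol capped. Benzyl rather than a silyl group is chosen so that no silyl triflate touches the ionisable allylic ether and no separate desilylation is needed.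

13 from 12 from 11 from 9. The vinyl carbon is cut back to a formyl group (Wittig), the ring D benzyl ether to the free phenol, and the formyl C–C bond to the arene C–H of 9. The formyl group does two jobs. It puts the carbon on the ring D position ortho to the future O1. By hydrogen bonding it also differentiates the two ring D hydroxyls, so that only the one destined to stay as the C7 oxygen is benzylated.

9 from 7 and 8. The interflavanyl C4–C6 bond is cut to the C4 cation of diol 7 and resorcinol 8. Resorcinol is symmetrical, so the only regiochemical issue is C4 versus C2 of the phenol, and the C3 hydroxyl of the cation directs attack to the trans face.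

7 from 6 from 5. The C4 oxygen is traced back to the ketone of fustin 5, which supplies upper C2 and C3 in the correct absolute sense. Only the phenols need capping (6).

4 from 3 from 2 from 1. The carbonate is cut to the cinnamyl alcohol 3, this to the ester 2, and the alkene to aldehyde 1 by a Horner–Wadsworth–Emmons disconnection that fixes the E geometry needed for clean allyl-iridium formation.

## Alternatives that were turned down

Alternative 1: Ring C of the upper unit is cut at O1–C2 and C3–C4, giving a ring A ortho-quinone methide and a styrene. The methide comes from the o-hydroxybenzhydrol A1, which already carries the complete lower unit on its carbinol carbon; the styrene is the (E)-β-silylstyrene A2. In the forward step the chiral phosphoric acid TRIP dehydrates A1 and the quinone methide adds A2 in a [4+2] sense to give the C3-silyl dimer A3, whose benzyldimethylsilyl group is later oxidised to the hydroxyl.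
- For it: two bonds, ring C and all three upper stereocentres arise in one catalytic step. The E geometry of A2 maps onto the 2,3-trans relation. The route is convergent.
- Against it: A1 presupposes the whole 2S,3S-cis lower unit, so the hardest part of the target is left to a separate asymmetric synthesis. The exo/endo preference that fixes C4 relative to C3, and the facial control by the catalyst, would have to hold with a large chiral aryl group on the methide carbon. A β-silylstyrene is a hindered, weakly reactive 2π partner. The C–Si oxidation must then be run among six benzyloxyarenes.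
- Comparison: on convergence and on what one step builds, Alternative 1 is stronger. The chosen route instead takes the three upper centres from fustin and a substrate-directed arylation, and spends its key step on the lower heterocycle, for which no chiral-pool source exists.

Alternative 2: Ring D itself is cut, at C4a–C5, back to the open-chain triketo acetal A4 attached to upper C4. In the forward step acid frees the aldehyde, the methylene that becomes C4a adds to it, and dehydration with enolisation aromatises the chain to the 5-substituted 2,4-dihydroxyacetophenone A5.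
- For it: the substitution pattern of ring D arises without any question of electrophilic regiochemistry. The chelated and free hydroxyls are differentiated from the start. The acetyl group is a handle for chalcone chemistry.
- Against it: A4 is a labile polyketone with competing aldol, Claisen and pyrone-forming modes. Attaching its carbon chain to upper C4 with the right configuration is no easier than arylation by resorcinol. After A5, all of ring F and both lower stereocentres are still to be made through a chalcone, an asymmetric oxidation, a cyclisation and a reduction.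
- Comparison: Alternative 2 equals the chosen route on certainty of the ring D pattern. The chosen route reaches the same pattern in two steps from resorcinol, through the symmetry of the nucleophile and the para selectivity of formylation, and gets a vinyl handle that leads straight to ring F.

Alternative 3: The lower O1–C2 bond is cut, with the (Z)-1,3-diarylpropene A6 (ring D oxygen acylated) as precursor. In the forward sequence the (Z)-alkene is epoxidised with the Jacobsen catalyst (salen)MnCl and m-CPBA/N-methylmorpholine N-oxide, carbonate in methanol frees the phenol, and camphorsulfonic acid lets the phenol oxygen open the epoxide at the benzylic carbon with inversion, closing ring F to the hexa-O-benzyl dimer A7.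
- For it: both lower stereocentres come from one catalytic asymmetric event and the cis relation is obtained directly, without an oxidation–reduction correction. After A7 only hydrogenolysis remains. On these points it is stronger than the chosen route, and cis-disubstituted aryl alkenes are the best substrates of that catalyst.
- Against it: the epoxide of a 3,4-dialkoxystyrene is extremely labile. Stepwise oxygen transfer can leak cis to trans, and opening at the doubly donor-stabilised benzylic carbon tends to go through a cation. Neither the cis geometry nor clean inversion at C2 is therefore assured, and these are the very centres the route exists to set. The Z-alkene must also be made and kept pure on a large substrate, and the oxidant meets a free upper 3-hydroxyl and electron-rich rings.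
- Comparison: the chosen route pays two extra steps. In return lower C2 is set in an allylic substitution and never reacts again, and C3 is set by two substrate-controlled steps with close precedent on O-benzyl flavan-3-ols.

Key step: step 12

## Remarks on the chemistry

- Assumption: (2R,3R)-fustin 5 is bought as the single enantiomer.
- L in step 10 is the phosphoramidite (R)-(1,1′-binaphthalene-2,2′-diyl) N,N-bis[(R)-1-phenylethyl]phosphoramidite. This enantiomer is expected to give the R ether by analogy with simple cinnamyl carbonates. The sense is to be confirmed on phenol first, and the mirror-image ligand taken if it is opposite.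
- The allylic ether carbon keeps one spatial arrangement from step 10 on. Its descriptor is R in 15, 16 and 17 and S in 19–22 only because C3, once oxygenated, outranks the aryl group.

## Steps

Step 1
Reactants: 1 3,4-bis(benzyloxy)benzaldehyde
Product: 2 ethyl (E)-3-[3,4-bis(benzyloxy)phenyl]prop-2-enoate
Conditions: (EtO)2P(O)CH2CO2Et, NaH, THF, 0 °C to rt
Reagents that add atoms: triethyl phosphonoacetate, CCOC(=O)CP(=O)(OCC)OCC
Why: Horner–Wadsworth–Emmons olefination; the stabilised phosphonate anion adds reversibly and collapses through the more stable oxaphosphetane to the E ester.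

Step 2
Reactants: 2 ethyl (E)-3-[3,4-bis(benzyloxy)phenyl]prop-2-enoate
Product: 3 (E)-3-[3,4-bis(benzyloxy)phenyl]prop-2-en-1-ol
Conditions: i-Bu2AlH (2.5 equiv), CH2Cl2, −78 to 0 °C; aq. KNaC4H4O6 (potassium sodium tartrate)
Reagents that add atoms: none
Why: Two hydride transfers from i-Bu2AlH reduce the conjugated ester in the 1,2 sense to the allylic alcohol; the alkene and the benzyl ethers are inert at low temperature.

Step 3
Reactants: 3 (E)-3-[3,4-bis(benzyloxy)phenyl]prop-2-en-1-ol
Product: 4 (E)-3-[3,4-bis(benzyloxy)phenyl]prop-2-en-1-yl methyl carbonate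
Conditions: ClCO2Me, pyridine, CH2Cl2, 0 °C
Reagents that add atoms: methyl chloroformate, COC(=O)Cl
Why: O-acylation of the primary alcohol with pyridine as acid scavenger; the linear methyl carbonate is the standard leaving group for iridium-catalysed allylic substitution.

Step 4
Reactants: 5 (2R,3R)-fustin
Product: 6 (2R,3R)-7-(benzyloxy)-2-[3,4-bis(benzyloxy)phenyl]-3-hydroxychroman-4-one
Conditions: BnBr (3.3 equiv), K2CO3, DMF, rt, N2
Reagents that add atoms: benzyl bromide, BrCc1ccccc1
Why: Williamson etherification of the three phenols, the only hydroxyls a carbonate base deprotonates; the α-ketol hydroxyl stays free, and mild base at room temperature under nitrogen avoids ring opening to the chalcone and oxidation to the flavonol.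

Step 5
Reactants: 6 (2R,3R)-7-(benzyloxy)-2-[3,4-bis(benzyloxy)phenyl]-3-hydroxychroman-4-one
Product: 7 (2R,3S,4R)-7-(benzyloxy)-2-[3,4-bis(benzyloxy)phenyl]chromane-3,4-diol
Conditions: NaBH4, THF/MeOH (1:1), 0 °C
Reagents that add atoms: none
Why: Borohydride reduction of the aryl ketone should give mainly the 3,4-trans diol; the C4 centre is ionised in step 6, so any 4-epimer converges on the same cation.

Step 6
Reactants: 7 (2R,3S,4R)-7-(benzyloxy)-2-[3,4-bis(benzyloxy)phenyl]chromane-3,4-diol; 8 resorcinol
Product: 9 (2R,3S,4R)-7-(benzyloxy)-2-[3,4-bis(benzyloxy)phenyl]-4-(2,4-dihydroxyphenyl)chroman-3-ol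
Conditions: 8 (5 equiv), BF3·OEt2 (0.5 equiv), 1,4-dioxane, 15 °C to rt
Reagents that add atoms: none
Why: Friedel–Crafts alkylation: BF3 ionises the benzylic C4 hydroxyl to a cation stabilised by the two ring A oxygens, and resorcinol attacks through its C4 on the face anti to the C3 hydroxyl, setting upper C4 as 3,4-trans (4R) under substrate control. The excess of 8 suppresses double alkylation.

Step 7
Reactants: 9 (2R,3S,4R)-7-(benzyloxy)-2-[3,4-bis(benzyloxy)phenyl]-4-(2,4-dihydroxyphenyl)chroman-3-ol
Product: 11 5-{(2R,3S,4R)-7-(benzyloxy)-2-[3,4-bis(benzyloxy)phenyl]-3-hydroxychroman-4-yl}-2,4-dihydroxybenzaldehyde, via aryl iminium chloride 10 (not isolated)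
Conditions: POCl3 (1.3 equiv), DMF (1.5 equiv), MeCN, −15 °C to rt; then H2O, 50 °C; K2CO3, MeOH, rt
Reagents that add atoms: N,N-dimethylformamide, CN(C)C=O; water, O
Why: Vilsmeier–Haack formylation: the chloroiminium salt attacks the free resorcinol ring, by far the most nucleophilic arene, at the open position para to one hydroxyl and ortho to the other (the carbon between the hydroxyls is shielded), and water hydrolyses iminium 10. Any O-formate formed on a hydroxyl is cleaved by the carbonate/methanol treatment.

Step 8
Reactants: 11 5-{(2R,3S,4R)-7-(benzyloxy)-2-[3,4-bis(benzyloxy)phenyl]-3-hydroxychroman-4-yl}-2,4-dihydroxybenzaldehyde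
Product: 12 4-(benzyloxy)-5-{(2R,3S,4S)-7-(benzyloxy)-2-[3,4-bis(benzyloxy)phenyl]-3-hydroxychroman-4-yl}-2-hydroxybenzaldehyde
Conditions: BnBr (1.05 equiv), KHCO3, KI (cat.), MeCN, 60 °C
Reagents that add atoms: benzyl bromide, BrCc1ccccc1
Why: Selective Williamson etherification: the hydroxyl para to the formyl group is the more acidic and is free, whereas the ortho hydroxyl is held in a hydrogen bond to the carbonyl, so one equivalent of benzyl bromide with a weak base alkylates only the former; the aliphatic hydroxyl is not deprotonated.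

Step 9
Reactants: 12 4-(benzyloxy)-5-{(2R,3S,4S)-7-(benzyloxy)-2-[3,4-bis(benzyloxy)phenyl]-3-hydroxychroman-4-yl}-2-hydroxybenzaldehyde
Product: 13 5-(benzyloxy)-4-{(2R,3S,4S)-7-(benzyloxy)-2-[3,4-bis(benzyloxy)phenyl]-3-hydroxychroman-4-yl}-2-vinylphenol
Conditions: Ph3PCH3Br (4 equiv), KOt-Bu (3.9 equiv), THF, 0 °C to rt
Reagents that add atoms: methyltriphenylphosphonium bromide, C[P+](c1ccccc1)(c1ccccc1)c1ccccc1.[Br-]
Why: Wittig methylenation; excess ylide first deprotonates the phenol and the alcohol and then converts the aldehyde to the styrene, as is usual for salicylaldehydes. The acid-sensitive vinylphenol is taken on at once.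

Step 10
Reactants: 13 5-(benzyloxy)-4-{(2R,3S,4S)-7-(benzyloxy)-2-[3,4-bis(benzyloxy)phenyl]-3-hydroxychroman-4-yl}-2-vinylphenol; 4 (E)-3-[3,4-bis(benzyloxy)phenyl]prop-2-en-1-yl methyl carbonate
Product: 15 (2R,3S,4S)-7-(benzyloxy)-4-[2-(benzyloxy)-4-({(1R)-1-[3,4-bis(benzyloxy)phenyl]prop-2-en-1-yl}oxy)-5-vinylphenyl]-2-[3,4-bis(benzyloxy)phenyl]chroman-3-ol, via lithium phenoxide 14 (not isolated)
Conditions: LiN(SiMe3)2 (1.0 equiv), THF, 0 °C; then 4 (1.3 equiv), [Ir(cod)Cl]2 (2 mol %), L (4 mol %, activated with n-PrNH2), THF, rt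
Reagents that add atoms: none
Why: Iridium-catalysed allylic etherification with a cyclometallated phosphoramidite complex: ionisation of 4 gives an allyl-iridium species (methyl carbonate leaves as CO2 and methoxide) and the aryloxide attacks the aryl-bearing terminus to give the branched ether. The ligand fixes the face, so the new stereocentre (lower C2, R here) is set under catalyst control; one equivalent of base deprotonates only the phenol.

Step 11
Reactants: 15 (2R,3S,4S)-7-(benzyloxy)-4-[2-(benzyloxy)-4-({(1R)-1-[3,4-bis(benzyloxy)phenyl]prop-2-en-1-yl}oxy)-5-vinylphenyl]-2-[3,4-bis(benzyloxy)phenyl]chroman-3-ol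
Product: 16 (2R,3S,4S)-3,7-bis(benzyloxy)-4-[2-(benzyloxy)-4-({(1R)-1-[3,4-bis(benzyloxy)phenyl]prop-2-en-1-yl}oxy)-5-vinylphenyl]-2-[3,4-bis(benzyloxy)phenyl]chromane
Conditions: NaH, BnBr, n-Bu4NI (cat.), THF/DMF, 0 °C to rt
Reagents that add atoms: benzyl bromide, BrCc1ccccc1
Why: Williamson etherification of the secondary alkoxide; the aryl allyl ether, the styrene and the benzyl ethers are stable to hydride base, whereas a silyl triflate could ionise the donor-substituted allylic ether.

Step 12
Reactants: 16 (2R,3S,4S)-3,7-bis(benzyloxy)-4-[2-(benzyloxy)-4-({(1R)-1-[3,4-bis(benzyloxy)phenyl]prop-2-en-1-yl}oxy)-5-vinylphenyl]-2-[3,4-bis(benzyloxy)phenyl]chromane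
Product: 17 (2R,3S,4S)-3,7-bis(benzyloxy)-4-{(2R)-7-(benzyloxy)-2-[3,4-bis(benzyloxy)phenyl]-2H-chromen-6-yl}-2-[3,4-bis(benzyloxy)phenyl]chromane
Conditions: second-generation Grubbs catalyst RuCl2(=CHPh)(H2IMes)(PCy3) (5 mol %), 1,4-benzoquinone (10 mol %), CH2Cl2 (5 mM, degassed), 40 °C, dark
Reagents that add atoms: none
Why: Ring-closing olefin metathesis by the Chauvin mechanism; the closest known reaction type is the closure of 2-vinylphenyl 1-arylallyl ethers to 2-aryl-2H-chromenes. The ruthenium benzylidene exchanges with one terminal alkene, most likely the vinyl group of the allylic ether. The new alkylidene adds across the ring D styrene in a [2+2] sense to a ruthenacyclobutane, and cycloreversion forms the lower C3=C4 bond, with ethylene lost over the cycle. Ring F thus closes as a six-membered ring by alkene–alkene union, and its endocyclic double bond can only be cis. No stereocentre is formed; lower C2 is not a reacting centre and keeps the configuration set in step 10. The selectivity needed is chemoselectivity, and 16 secures it by holding exactly two alkenes, both monosubstituted, beside arenes and ethers that the catalyst ignores. High dilution favours closure over dimerisation, loss of ethylene drives the reaction, and benzoquinone intercepts ruthenium hydrides that would move the allyl double bond towards oxygen.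

Step 13
Reactants: 17 (2R,3S,4S)-3,7-bis(benzyloxy)-4-{(2R)-7-(benzyloxy)-2-[3,4-bis(benzyloxy)phenyl]-2H-chromen-6-yl}-2-[3,4-bis(benzyloxy)phenyl]chromane
Product: 19 (2S,3R)-7-(benzyloxy)-6-{(2R,3S,4S)-3,7-bis(benzyloxy)-2-[3,4-bis(benzyloxy)phenyl]chroman-4-yl}-2-[3,4-bis(benzyloxy)phenyl]chroman-3-ol, via lower C3 alkylborane 18 (not isolated)
Conditions: BH3·THF (3 equiv), THF, 0 °C to rt; then 3 M NaOH, 30% H2O2, 0 °C to rt
Reagents that add atoms: borane–tetrahydrofuran (boron of 18), B.C1CCOC1; hydrogen peroxide, OO
Why: Hydroboration–oxidation: syn addition of B–H puts boron on C3, because hydride goes to benzylic C4 (supported by the para benzyloxy group of ring D) and the allylic oxygen also directs boron to C3, and on the face away from ring E. Oxidation with retention gives the 2,3-trans alcohol, so lower C3 (R) is set by substrate control from C2.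

Step 14
Reactants: 19 (2S,3R)-7-(benzyloxy)-6-{(2R,3S,4S)-3,7-bis(benzyloxy)-2-[3,4-bis(benzyloxy)phenyl]chroman-4-yl}-2-[3,4-bis(benzyloxy)phenyl]chroman-3-ol
Product: 20 (2S)-7-(benzyloxy)-6-{(2R,3S,4S)-3,7-bis(benzyloxy)-2-[3,4-bis(benzyloxy)phenyl]chroman-4-yl}-2-[3,4-bis(benzyloxy)phenyl]chroman-3-one
Conditions: Dess–Martin periodinane, NaHCO3, CH2Cl2, 0 °C to rt
Reagents that add atoms: none
Why: Dess–Martin oxidation of the secondary alcohol under buffered, non-enolising conditions, the usual way from O-benzyl 2,3-trans flavan-3-ols to flavan-3-ones; the ketone is used without storage.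

Step 15
Reactants: 20 (2S)-7-(benzyloxy)-6-{(2R,3S,4S)-3,7-bis(benzyloxy)-2-[3,4-bis(benzyloxy)phenyl]chroman-4-yl}-2-[3,4-bis(benzyloxy)phenyl]chroman-3-one
Product: 21 (2S,3S)-7-(benzyloxy)-6-{(2R,3S,4S)-3,7-bis(benzyloxy)-2-[3,4-bis(benzyloxy)phenyl]chroman-4-yl}-2-[3,4-bis(benzyloxy)phenyl]chroman-3-ol
Conditions: LiBH(s-Bu)3 (L-Selectride), THF, −78 °C; aq. NH4Cl
Reagents that add atoms: none
Why: Bulky-hydride ketone reduction: LiBH(s-Bu)3 attacks the C3 carbonyl from the face opposite ring E, so the hydroxyl ends cis to the aryl group (lower C3, S, substrate control). At −78 °C reduction is faster than enolisation towards C2, which keeps C2 intact.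

Step 16
Reactants: 21 (2S,3S)-7-(benzyloxy)-6-{(2R,3S,4S)-3,7-bis(benzyloxy)-2-[3,4-bis(benzyloxy)phenyl]chroman-4-yl}-2-[3,4-bis(benzyloxy)phenyl]chroman-3-ol
Product: 22 (2R,3S,4R)-2-(3,4-dihydroxyphenyl)-4-[(2S,3S)-2-(3,4-dihydroxyphenyl)-3,7-dihydroxychroman-6-yl]chromane-3,7-diol
Conditions: H2 (1 atm), Pd(OH)2 on carbon, THF/MeOH (1:1), rt
Reagents that add atoms: none
Why: Catalytic hydrogenolysis of all seven benzyl ethers under neutral conditions; the cyclic benzylic C2–O bonds and the C4–C6 bond of flavans are cleaved much more slowly than O-benzyl groups, so the polyphenol is released without epimerisation.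

## Compound list

1 | 3,4-bis(benzyloxy)benzaldehyde | O=Cc1ccc(OCc2ccccc2)c(OCc2ccccc2)c1 | starting material
2 | ethyl (E)-3-[3,4-bis(benzyloxy)phenyl]prop-2-enoate | CCOC(=O)/C=C/c1ccc(OCc2ccccc2)c(OCc2ccccc2)c1 | intermediate
3 | (E)-3-[3,4-bis(benzyloxy)phenyl]prop-2-en-1-ol | OC/C=C/c1ccc(OCc2ccccc2)c(OCc2ccccc2)c1 | intermediate
4 | (E)-3-[3,4-bis(benzyloxy)phenyl]prop-2-en-1-yl methyl carbonate | COC(=O)OC/C=C/c1ccc(OCc2ccccc2)c(OCc2ccccc2)c1 | intermediate
5 | (2R,3R)-fustin, (2R,3R)-2-(3,4-dihydroxyphenyl)-3,7-dihydroxychroman-4-one | Oc1ccc2c(c1)O[C@H](c1ccc(O)c(O)c1)[C@@H](O)C2=O | starting material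
6 | (2R,3R)-7-(benzyloxy)-2-[3,4-bis(benzyloxy)phenyl]-3-hydroxychroman-4-one | c9ccccc9COc1ccc2c(c1)O[C@H](c1ccc(OCc9ccccc9)c(OCc9ccccc9)c1)[C@@H](O)C2=O | intermediate
7 | (2R,3S,4R)-7-(benzyloxy)-2-[3,4-bis(benzyloxy)phenyl]chromane-3,4-diol (2,3-trans-3,4-trans) | c9ccccc9COc1ccc2c(c1)O[C@H](c1ccc(OCc9ccccc9)c(OCc9ccccc9)c1)[C@@H](O)[C@@H]2O | intermediate
8 | resorcinol | Oc1cccc(O)c1 | starting material
9 | (2R,3S,4R)-7-(benzyloxy)-2-[3,4-bis(benzyloxy)phenyl]-4-(2,4-dihydroxyphenyl)chroman-3-ol (all-trans) | c9ccccc9COc1ccc2c(c1)O[C@H](c1ccc(OCc9ccccc9)c(OCc9ccccc9)c1)[C@@H](O)[C@@H]2c1ccc(O)cc1O | intermediate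
10 | N-[(5-{(2R,3S,4R)-7-(benzyloxy)-2-[3,4-bis(benzyloxy)phenyl]-3-hydroxychroman-4-yl}-2,4-dihydroxyphenyl)methylidene]-N-methylmethanaminium chloride | c9ccccc9COc1ccc2c(c1)O[C@H](c1ccc(OCc9ccccc9)c(OCc9ccccc9)c1)[C@@H](O)[C@@H]2c1cc(C=[N+](C)C)c(O)cc1O.[Cl-] | intermediate (not isolated)
11 | 5-{(2R,3S,4R)-7-(benzyloxy)-2-[3,4-bis(benzyloxy)phenyl]-3-hydroxychroman-4-yl}-2,4-dihydroxybenzaldehyde | c9ccccc9COc1ccc2c(c1)O[C@H](c1ccc(OCc9ccccc9)c(OCc9ccccc9)c1)[C@@H](O)[C@@H]2c1cc(C=O)c(O)cc1O | intermediate
12 | 4-(benzyloxy)-5-{(2R,3S,4S)-7-(benzyloxy)-2-[3,4-bis(benzyloxy)phenyl]-3-hydroxychroman-4-yl}-2-hydroxybenzaldehyde | c9ccccc9COc1ccc2c(c1)O[C@H](c1ccc(OCc9ccccc9)c(OCc9ccccc9)c1)[C@@H](O)[C@@H]2c1cc(C=O)c(O)cc1OCc9ccccc9 | intermediate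
13 | 5-(benzyloxy)-4-{(2R,3S,4S)-7-(benzyloxy)-2-[3,4-bis(benzyloxy)phenyl]-3-hydroxychroman-4-yl}-2-vinylphenol | c9ccccc9COc1ccc2c(c1)O[C@H](c1ccc(OCc9ccccc9)c(OCc9ccccc9)c1)[C@@H](O)[C@@H]2c1cc(C=C)c(O)cc1OCc9ccccc9 | intermediate
14 | lithium 5-(benzyloxy)-4-{(2R,3S,4S)-7-(benzyloxy)-2-[3,4-bis(benzyloxy)phenyl]-3-hydroxychroman-4-yl}-2-vinylphenoxide | [Li+].c9ccccc9COc1ccc2c(c1)O[C@H](c1ccc(OCc9ccccc9)c(OCc9ccccc9)c1)[C@@H](O)[C@@H]2c1cc(C=C)c([O-])cc1OCc9ccccc9 | intermediate (not isolated)
15 | (2R,3S,4S)-7-(benzyloxy)-4-[2-(benzyloxy)-4-({(1R)-1-[3,4-bis(benzyloxy)phenyl]prop-2-en-1-yl}oxy)-5-vinylphenyl]-2-[3,4-bis(benzyloxy)phenyl]chroman-3-ol | c9ccccc9COc1ccc2c(c1)O[C@H](c1ccc(OCc9ccccc9)c(OCc9ccccc9)c1)[C@@H](O)[C@@H]2c1cc(C=C)c(cc1OCc9ccccc9)O[C@@H](c1ccc(OCc9ccccc9)c(OCc9ccccc9)c1)C=C | intermediate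
16 | (2R,3S,4S)-3,7-bis(benzyloxy)-4-[2-(benzyloxy)-4-({(1R)-1-[3,4-bis(benzyloxy)phenyl]prop-2-en-1-yl}oxy)-5-vinylphenyl]-2-[3,4-bis(benzyloxy)phenyl]chromane | c9ccccc9COc1ccc2c(c1)O[C@H](c1ccc(OCc9ccccc9)c(OCc9ccccc9)c1)[C@@H](OCc9ccccc9)[C@@H]2c1cc(C=C)c(cc1OCc9ccccc9)O[C@@H](c1ccc(OCc9ccccc9)c(OCc9ccccc9)c1)C=C | intermediate (precursor of the key step)
17 | (2R,3S,4S)-3,7-bis(benzyloxy)-4-{(2R)-7-(benzyloxy)-2-[3,4-bis(benzyloxy)phenyl]-2H-chromen-6-yl}-2-[3,4-bis(benzyloxy)phenyl]chromane | c9ccccc9COc1ccc2c(c1)O[C@H](c1ccc(OCc9ccccc9)c(OCc9ccccc9)c1)[C@@H](OCc9ccccc9)[C@@H]2c1cc2c(cc1OCc9ccccc9)O[C@@H](c1ccc(OCc9ccccc9)c(OCc9ccccc9)c1)C=C2 | intermediate (product of the key step)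
18 | lower C3 borane of 17: BH2 on lower C3 trans to ring E, hydrogen on lower C4 | c9ccccc9COc1ccc2c(c1)O[C@H](c1ccc(OCc9ccccc9)c(OCc9ccccc9)c1)[C@@H](OCc9ccccc9)[C@@H]2c1cc2c(cc1OCc9ccccc9)O[C@@H](c1ccc(OCc9ccccc9)c(OCc9ccccc9)c1)[C@H](B)C2 | intermediate (not isolated)
19 | (2S,3R)-7-(benzyloxy)-6-{(2R,3S,4S)-3,7-bis(benzyloxy)-2-[3,4-bis(benzyloxy)phenyl]chroman-4-yl}-2-[3,4-bis(benzyloxy)phenyl]chroman-3-ol (lower unit 2,3-trans) | c9ccccc9COc1ccc2c(c1)O[C@H](c1ccc(OCc9ccccc9)c(OCc9ccccc9)c1)[C@@H](OCc9ccccc9)[C@@H]2c1cc2c(cc1OCc9ccccc9)O[C@@H](c1ccc(OCc9ccccc9)c(OCc9ccccc9)c1)[C@H](O)C2 | intermediate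
20 | (2S)-7-(benzyloxy)-6-{(2R,3S,4S)-3,7-bis(benzyloxy)-2-[3,4-bis(benzyloxy)phenyl]chroman-4-yl}-2-[3,4-bis(benzyloxy)phenyl]chroman-3-one | c9ccccc9COc1ccc2c(c1)O[C@H](c1ccc(OCc9ccccc9)c(OCc9ccccc9)c1)[C@@H](OCc9ccccc9)[C@@H]2c1cc2c(cc1OCc9ccccc9)O[C@@H](c1ccc(OCc9ccccc9)c(OCc9ccccc9)c1)C(=O)C2 | intermediate
21 | (2S,3S)-7-(benzyloxy)-6-{(2R,3S,4S)-3,7-bis(benzyloxy)-2-[3,4-bis(benzyloxy)phenyl]chroman-4-yl}-2-[3,4-bis(benzyloxy)phenyl]chroman-3-ol (lower unit 2,3-cis; hepta-O-benzyl ether of 22) | c9ccccc9COc1ccc2c(c1)O[C@H](c1ccc(OCc9ccccc9)c(OCc9ccccc9)c1)[C@@H](OCc9ccccc9)[C@@H]2c1cc2c(cc1OCc9ccccc9)O[C@@H](c1ccc(OCc9ccccc9)c(OCc9ccccc9)c1)[C@@H](O)C2 | intermediate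
22 | (2R,3S,4R)-2-(3,4-dihydroxyphenyl)-4-[(2S,3S)-2-(3,4-dihydroxyphenyl)-3,7-dihydroxychroman-6-yl]chromane-3,7-diol | Oc1ccc2c(c1)O[C@H](c1ccc(O)c(O)c1)[C@@H](O)[C@@H]2c1cc2c(cc1O)O[C@@H](c1ccc(O)c(O)c1)[C@@H](O)C2 | target

## Step count and least certain steps

Total step count: 16. Longest linear sequence: 13 steps (steps 4–16, from fustin 5). The carbonate branch (steps 1–3) joins at step 10.

Step 12 (key step). The allyl double bond may migrate towards oxygen under ruthenium hydride species formed as the catalyst decays, which would be followed by a ring-contracting metathesis; slow closure would also allow oligomerisation through the styrene, and the flavene may ionise or oxidise during isolation. The cause is that the O–CH(Ar)–CH=CH2 unit is a doubly activated allylic system and the donor-substituted ring D styrene is a slow olefin partner.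
Fallback, from alcohol 3 and salicylaldehyde 12, returning at 17: ring F is closed by condensation instead of metathesis.
- MnO2 oxidation of 3 would give (E)-3-[3,4-bis(benzyloxy)phenyl]prop-2-enal F1.
- An aminocatalytic oxa-Michael/aldol condensation of 12 with F1 (α,α-diphenylprolinol trimethylsilyl ether, 2-nitrobenzoic acid, toluene) would add the phenol oxygen to the iminium ion and close the ring by aldol dehydration. The product would be 7-(benzyloxy)-6-{(2R,3S,4S)-7-(benzyloxy)-2-[3,4-bis(benzyloxy)phenyl]-3-hydroxychroman-4-yl}-2-[3,4-bis(benzyloxy)phenyl]-2H-chromene-3-carbaldehyde F2, with lower C2 set by the choice of catalyst enantiomer.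
- Decarbonylation with stoichiometric RhCl(PPh3)3 in toluene at 90 °C would give (2R,3S,4S)-7-(benzyloxy)-4-{(2R)-7-(benzyloxy)-2-[3,4-bis(benzyloxy)phenyl]-2H-chromen-6-yl}-2-[3,4-bis(benzyloxy)phenyl]chroman-3-ol F3.
- Benzylation of the upper 3-hydroxyl (NaH, BnBr) would lead to 17.

Step 10. The branched-to-linear ratio and the configuration at lower C2 may erode through reversible ionisation of the product at iridium, because the 3,4-dialkoxycinnamyl system forms an unusually stable allyl cation equivalent. The ortho-vinyl aryloxide may also react slowly.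
Fallback, from aldehyde 1 and phenol 13, returning at 15: the ether bond is made by inversion at a preformed stereocentre.
- CH2=CHMgBr would add to 1 to give racemic 1-[3,4-bis(benzyloxy)phenyl]prop-2-en-1-ol F4.
- Lipase-catalysed acetylation (Candida antarctica lipase B, vinyl acetate) is expected to convert the R enantiomer to (R)-1-[3,4-bis(benzyloxy)phenyl]prop-2-en-1-yl acetate F6 and leave (S)-1-[3,4-bis(benzyloxy)phenyl]prop-2-en-1-ol F5.
- A Mitsunobu reaction of 13 with F5 (PPh3, diisopropyl azodicarboxylate, toluene, 0 °C) would form the aryl ether with inversion, giving 15. The hindered upper 3-hydroxyl of 13 should be activated far more slowly than the allylic alcohol.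

Step 13. Boron may be delivered to C4 instead of C3, or the C3 borane may undergo β-elimination across the C2–O1 bond with opening of ring F, since the leaving group would be an aryloxide.
Fallback, from 17, returning at 19: oxygen is introduced by osmylation and the surplus oxygen removed.
- Dihydroxylation (OsO4 cat., N-methylmorpholine N-oxide, acetone/water) anti to ring E would give the lower-unit 2,3-trans-3,4-cis 3,4-diol of 17 F7.
- Ionic deoxygenation of its benzylic C4 hydroxyl (Et3SiH, CF3CO2H, CH2Cl2, −20 °C) would leave the 3-hydroxyl in place and give 19. The C4 cation is the one stabilised by the para benzyloxy group of ring D.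

Step 6. Resorcinol may attack the C4 cation on the face syn to the C3 hydroxyl, giving the 3,4-cis epimer, and 9 may be alkylated a second time, because facial control comes from a single neighbouring hydroxyl and the product is itself a nucleophilic resorcinol.
Fallback, from 7, returning at 9: neighbouring-group control.
- Acetylation (Ac2O, pyridine) would give the 3,4-di-O-acetate of 7 F8.
- With BF3·OEt2 and resorcinol, the 3-acetoxy group would assist ionisation at C4 as a cis-fused acetoxonium ion, which can only be opened from the opposite face. This would give the 3-O-acetate of 9 F9 as the 3,4-trans isomer.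
- K2CO3 in methanol would remove the acetate and give 9.

Step 7. The chloroiminium salt may formylate ring A or the carbon between the two ring D hydroxyls, and may formylate or chlorinate the upper C3 hydroxyl, because it is an unselective electrophile towards any electron-rich site or free hydroxyl.
Fallback, from 9, returning directly at 11: a phenoxide-directed ortho-formylation (MgCl2, Et3N, paraformaldehyde, MeCN, reflux). Only a magnesium aryloxide can deliver formaldehyde to its own ortho carbon, followed by hydride transfer to a second formaldehyde, so ring A and the aliphatic hydroxyl cannot react. This fallback makes no compound outside the list (F0).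

## Further compounds

F1 | step 12 | (E)-3-[3,4-bis(benzyloxy)phenyl]prop-2-enal | O=C/C=C/c1ccc(OCc2ccccc2)c(OCc2ccccc2)c1
F2 | step 12 | 7-(benzyloxy)-6-{(2R,3S,4S)-7-(benzyloxy)-2-[3,4-bis(benzyloxy)phenyl]-3-hydroxychroman-4-yl}-2-[3,4-bis(benzyloxy)phenyl]-2H-chromene-3-carbaldehyde (lower C2 as in 17) | c9ccccc9COc1ccc2c(c1)O[C@H](c1ccc(OCc9ccccc9)c(OCc9ccccc9)c1)[C@@H](O)[C@@H]2c1cc2c(cc1OCc9ccccc9)O[C@@H](c1ccc(OCc9ccccc9)c(OCc9ccccc9)c1)C(C=O)=C2
F3 | step 12 | (2R,3S,4S)-7-(benzyloxy)-4-{(2R)-7-(benzyloxy)-2-[3,4-bis(benzyloxy)phenyl]-2H-chromen-6-yl}-2-[3,4-bis(benzyloxy)phenyl]chroman-3-ol | c9ccccc9COc1ccc2c(c1)O[C@H](c1ccc(OCc9ccccc9)c(OCc9ccccc9)c1)[C@@H](O)[C@@H]2c1cc2c(cc1OCc9ccccc9)O[C@@H](c1ccc(OCc9ccccc9)c(OCc9ccccc9)c1)C=C2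
F4 | step 10 | racemic 1-[3,4-bis(benzyloxy)phenyl]prop-2-en-1-ol | C=CC(O)c1ccc(OCc2ccccc2)c(OCc2ccccc2)c1
F5 | step 10 | (S)-1-[3,4-bis(benzyloxy)phenyl]prop-2-en-1-ol | C=C[C@H](O)c1ccc(OCc2ccccc2)c(OCc2ccccc2)c1
F6 | step 10 | (R)-1-[3,4-bis(benzyloxy)phenyl]prop-2-en-1-yl acetate | C=C[C@@H](OC(C)=O)c1ccc(OCc2ccccc2)c(OCc2ccccc2)c1
F7 | step 13 | lower-unit 2,3-trans-3,4-cis 3,4-diol of 17 (both hydroxyls anti to ring E) | c9ccccc9COc1ccc2c(c1)O[C@H](c1ccc(OCc9ccccc9)c(OCc9ccccc9)c1)[C@@H](OCc9ccccc9)[C@@H]2c1cc2c(cc1OCc9ccccc9)O[C@@H](c1ccc(OCc9ccccc9)c(OCc9ccccc9)c1)[C@H](O)[C@@H]2O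
F8 | step 6 | 3,4-di-O-acetate of 7 | c9ccccc9COc1ccc2c(c1)O[C@H](c1ccc(OCc9ccccc9)c(OCc9ccccc9)c1)[C@@H](OC(C)=O)[C@@H]2OC(C)=O
F9 | step 6 | 3-O-acetate of 9 | c9ccccc9COc1ccc2c(c1)O[C@H](c1ccc(OCc9ccccc9)c(OCc9ccccc9)c1)[C@@H](OC(C)=O)[C@@H]2c1ccc(O)cc1O
F0 | step 7 | none | none
A1 | alternative 1 | [4-(benzyloxy)-2-hydroxyphenyl]{(2S,3S)-3,7-bis(benzyloxy)-2-[3,4-bis(benzyloxy)phenyl]chroman-6-yl}methanol (carbinol configuration immaterial) | OC(c1ccc(OCc9ccccc9)cc1O)c1cc2c(cc1OCc9ccccc9)O[C@@H](c1ccc(OCc9ccccc9)c(OCc9ccccc9)c1)[C@@H](OCc9ccccc9)C2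
A2 | alternative 1 | benzyl{(E)-2-[3,4-bis(benzyloxy)phenyl]ethenyl}dimethylsilane | C[Si](C)(Cc1ccccc1)/C=C/c1ccc(OCc2ccccc2)c(OCc2ccccc2)c1
A3 | alternative 1 | per-O-benzyl dimer with a benzyldimethylsilyl group in place of the upper C3 hydroxyl | c9ccccc9COc1ccc2c(c1)O[C@H](c1ccc(OCc9ccccc9)c(OCc9ccccc9)c1)[C@@H]([Si](C)(C)Cc9ccccc9)[C@@H]2c1cc2c(cc1OCc9ccccc9)O[C@@H](c1ccc(OCc9ccccc9)c(OCc9ccccc9)c1)[C@@H](OCc9ccccc9)C2
A4 | alternative 2 | 2-{(2R,3S,4R)-3,7-bis(benzyloxy)-2-[3,4-bis(benzyloxy)phenyl]chroman-4-yl}-1,1-dimethoxyoctane-3,5,7-trione (chain C2 undefined) | c9ccccc9COc1ccc2c(c1)O[C@H](c1ccc(OCc9ccccc9)c(OCc9ccccc9)c1)[C@@H](OCc9ccccc9)[C@@H]2C(C(OC)OC)C(=O)CC(=O)CC(C)=O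
A5 | alternative 2 | 1-(5-{(2R,3S,4R)-3,7-bis(benzyloxy)-2-[3,4-bis(benzyloxy)phenyl]chroman-4-yl}-2,4-dihydroxyphenyl)ethanone | c9ccccc9COc1ccc2c(c1)O[C@H](c1ccc(OCc9ccccc9)c(OCc9ccccc9)c1)[C@@H](OCc9ccccc9)[C@@H]2c1cc(C(C)=O)c(O)cc1O
A6 | alternative 3 | 5-(benzyloxy)-4-{(2R,3S,4S)-7-(benzyloxy)-2-[3,4-bis(benzyloxy)phenyl]-3-hydroxychroman-4-yl}-2-{(Z)-3-[3,4-bis(benzyloxy)phenyl]prop-2-en-1-yl}phenyl acetate | c9ccccc9COc1ccc2c(c1)O[C@H](c1ccc(OCc9ccccc9)c(OCc9ccccc9)c1)[C@@H](O)[C@@H]2c1cc(C/C=C\c3ccc(OCc9ccccc9)c(OCc9ccccc9)c3)c(OC(C)=O)cc1OCc9ccccc9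
A7 | alternative 3 | hexa-O-benzyl ether of 22 with both C3 hydroxyls free | c9ccccc9COc1ccc2c(c1)O[C@H](c1ccc(OCc9ccccc9)c(OCc9ccccc9)c1)[C@@H](O)[C@@H]2c1cc2c(cc1OCc9ccccc9)O[C@@H](c1ccc(OCc9ccccc9)c(OCc9ccccc9)c1)[C@@H](O)C2
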